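Ring A of the chroman-2-one (C4a, C5, C6, C7, C8, C8a) carries oxygen at C5, C7 and C8a and the acyl group at C8. It is cut at C4a–C8a and C7–C8 into a 1-methoxy-1,3-bis(silyloxy)diene (C4a to C7, already holding the C4 stereocentre from desymmetrised 3-phenylglutaric anhydride) and an ethoxy ynone (C8, C8a with the ketone chain). One cycloaddition–aromatisation builds the arene and leaves its three oxygens differently masked: silyl ether at C5, free phenol at C7, ethyl ether at C8a. Lactonisation can therefore be directed to C8a alone. The spectator arm is kept as the methyl ester and the diene is made by soft enolisation.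

Key step: step 7

Assumption: of the two pseudo-enantiomeric cinchona catalysts (quinine- or quinidine-derived), the one that opens 1 to the S hemiester 2 is used; the sense is to be confirmed by the sign of rotation of 2, and nothing else in the route depends on the alkaloid series.

Step 1
Reactants: 1 3-phenylglutaric anhydride
Product: 2 (3S)-5-methoxy-5-oxo-3-phenylpentanoic acid
Conditions: MeOH (10 equiv), quinine- or quinidine-derived 9-amino-9-deoxy-epi-cinchona 3,5-bis(trifluoromethyl)benzenesulfonamide (10 mol %), MTBE, 20 °C
Reagents that add atoms: methanol, CO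
Why: Organocatalytic alcoholytic desymmetrisation of a prochiral cyclic anhydride (general-base activation of methanol, hydrogen-bond activation of one enantiotopic carbonyl) sets the only stereocentre and should leave free the acid arm that is homologated next, so no ester exchange is needed.

Step 2
Reactants: 2 (3S)-5-methoxy-5-oxo-3-phenylpentanoic acid
Product: 4 dimethyl (5S)-3-oxo-5-phenylheptanedioate, via acyl imidazolide 3 (not isolated)
Conditions: CDI, THF, 20 °C; then Mg(O2CCH2CO2Me)2, THF, 20 → 40 °C; 1 M HCl work-up
Reagents that add atoms: magnesium bis(methyl malonate), COC(=O)CC(=O)[O-].COC(=O)CC(=O)[O-].[Mg+2]; 1,1'-carbonyldiimidazole, O=C(n1ccnc1)n1ccnc1 (its imidazole is retained only in 3)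
Why: Masamune–Brooks decarboxylative Claisen homologation of the acyl imidazolide with the magnesium malonate half-ester should give the β-keto ester under neutral conditions that touch neither the spectator methyl ester nor the β-stereocentre.

Step 3
Reactants: 4 dimethyl (5S)-3-oxo-5-phenylheptanedioate
Product: 5 dimethyl (5S)-3-(tert-butyldimethylsilyloxy)-5-phenylhept-2-enedioate (enol ether geometry not controlled and not needed)
Conditions: TBSOTf (1.1 equiv), Et3N (1.5 equiv), CH2Cl2, 0 °C
Reagents that add atoms: tert-butyldimethylsilyl trifluoromethanesulfonate, CC(C)(C)[Si](C)(C)OS(=O)(=O)C(F)(F)F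
Why: Soft enolisation and O-silylation of a β-keto ester should give the conjugated silyl enol ether regioselectively, placing the robust silyl group on the oxygen that becomes O5, where it must later block lactonisation.

Step 4
Reactants: 5 dimethyl (5S)-3-(tert-butyldimethylsilyloxy)-5-phenylhept-2-enedioate
Product: 6 methyl (3R)-5-(tert-butyldimethylsilyloxy)-7-methoxy-3-phenyl-7-(trimethylsilyloxy)hepta-4,6-dienoate (4Z expected; geometry of both double bonds without consequence)
Conditions: TMSOTf (1.2 equiv), Et3N (2 equiv), Et2O, 0 → 20 °C; decant from the ammonium triflate, concentrate, use crude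
Reagents that add atoms: trimethylsilyl trifluoromethanesulfonate, C[Si](C)(C)OS(=O)(=O)C(F)(F)F
Why: Vinylogous soft enolisation (O-silylation of the vinylogous carbonate carbonyl, then γ-deprotonation by the amine) should form the 1-alkoxy-1,3-bis(silyloxy)diene without a lithium amide, which would also enolise the spectator ester; the simple ester is far less activated and the benzylic stereocentre has no acidic hydrogen.

Step 5
Reactants: 7 3-phenylpropanoyl chloride
Product: 8 N-methoxy-N-methyl-3-phenylpropanamide
Conditions: MeNH(OMe)·HCl, Et3N, CH2Cl2, 0 → 20 °C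
Reagents that add atoms: N,O-dimethylhydroxylamine hydrochloride, CNOC.Cl
Why: N-Acylation of the hydroxylamine by the acid chloride gives the Weinreb amide.

Step 6
Reactants: 9 ethoxyacetylene; 8 N-methoxy-N-methyl-3-phenylpropanamide
Product: 12 1-ethoxy-5-phenylpent-1-yn-3-one, via lithium ethoxyacetylide 10 (not isolated), via tetrahedral adduct 11 (not isolated)
Conditions: n-BuLi, THF, −78 °C; then 8, −78 → −20 °C; cold sat. aq. NH4Cl; Et3N-deactivated silica
Reagents that add atoms: n-butyllithium, CCCC[Li] (lithium retained only in 10 and 11)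
Why: Weinreb ketone synthesis, in which the acetylide adds once and chelated adduct 11 collapses to the ynone only on cold, nearly neutral work-up, which also spares the acid-sensitive ynol ether.

Step 7
Reactants: 6 methyl (3R)-5-(tert-butyldimethylsilyloxy)-7-methoxy-3-phenyl-7-(trimethylsilyloxy)hepta-4,6-dienoate; 12 1-ethoxy-5-phenylpent-1-yn-3-one
Product: 15 methyl (3S)-3-[6-(tert-butyldimethylsilyloxy)-2-ethoxy-4-hydroxy-3-(3-phenylpropanoyl)phenyl]-3-phenylpropanoate, via cyclohexadiene cycloadduct 13 (not isolated), via aryl trimethylsilyl ether 14 (not isolated)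
Conditions: 12 (1.5 equiv), toluene (1 M), 20 → 60 °C; then 1 M HCl, THF, 0 °C
Reagents that add atoms: none
Why: The electron-rich diene and the polarised ynone should combine thermally in a regiochemically matched, probably asynchronous [4+2] cycloaddition (limiting case: Mukaiyama–Michael addition then ring closure), in which diene terminus C4 of 6 (future C4a) bonds to the ethoxy-bearing β-carbon of 12 (future C8a) and the ketene acetal carbon C7 bonds to the ynone α-carbon (future C8); cycloadduct 13 then loses methanol across C7 and C4a to give arene 14, whose labile trimethylsilyl ether is hydrolysed on work-up to the ketone-chelated phenol 15. The closest known reaction type is the Diels–Alder/aromatisation of 1-alkoxy-1,3-bis(silyloxy)buta-1,3-dienes with acetylenic ketones and esters to give resorcinols, here extended to a donor-substituted ynone and a substituted diene terminus. Ring A is closed as a six-membered carbocycle by the cycloaddition itself (in the stepwise limit, a 6-exo-trig attack of the allenolate carbon on the silyloxy-stabilised carboxonium carbon). No new stereocentre persists, because the sp3 centres at C4a and C7 of 13 are erased by aromatisation, and the existing benzylic centre is a spectator with no acidic or ionisable bond under neutral thermal conditions. The selectivity needed is regiochemical and is secured by polarity matching: both oxygen donors of the diene place the largest HOMO coefficient at C4 of 6, while the ketone makes the ethoxy-bearing carbon of 12 the electrophilic site. Omitting Lewis acids disfavours the competing formal [3+3] closure through C6 onto the ketone carbonyl, and staying at or below 60 °C avoids retro-ene loss of ethylene from the ynol ether and 1,5-hydrogen shifts in the diene.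

Step 8
Reactants: 15 methyl (3S)-3-[6-(tert-butyldimethylsilyloxy)-2-ethoxy-4-hydroxy-3-(3-phenylpropanoyl)phenyl]-3-phenylpropanoate
Product: 17 methyl (3S)-3-[6-(tert-butyldimethylsilyloxy)-2,4-dihydroxy-3-(3-phenylpropanoyl)phenyl]-3-phenylpropanoate, via bis(dichloroboryl) ether 16 (not isolated)
Conditions: BCl3 (3 equiv), n-Bu4NI (1.5 equiv), CH2Cl2, −78 → 0 °C; aq. NaHCO3
Reagents that add atoms: boron trichloride, ClB(Cl)Cl (boron and chlorine retained only in 16)
Why: Lewis acid-assisted SN2 dealkylation of the only alkyl aryl ether, activated by the ortho ketone; because the C7 phenol is first tied up as its boron chelate, excess BCl3 and iodide as external nucleophile are used, and the hindered aryl silyl ether and the methyl ester should survive at or below 0 °C.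

Step 9
Reactants: 17 methyl (3S)-3-[6-(tert-butyldimethylsilyloxy)-2,4-dihydroxy-3-(3-phenylpropanoyl)phenyl]-3-phenylpropanoate
Product: 18 (4S)-5-(tert-butyldimethylsilyloxy)-7-hydroxy-4-phenyl-8-(3-phenylpropanoyl)chroman-2-one
Conditions: CSA (20 mol %), 5 Å MS, toluene, 80 °C
Reagents that add atoms: none
Why: Acid-catalysed intramolecular transesterification (lactonisation) should close the six-membered lactone at a single site, since only the C8a phenol is both free and ortho to the propanoate chain (O5 is silylated, the C7 phenol is para).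

Step 10
Reactants: 18 (4S)-5-(tert-butyldimethylsilyloxy)-7-hydroxy-4-phenyl-8-(3-phenylpropanoyl)chroman-2-one
Product: 19 (4S)-5,7-dihydroxy-4-phenyl-8-(3-phenylpropanoyl)chroman-2-one
Conditions: HF·pyridine, THF, 0 → 20 °C
Reagents that add atoms: none
Why: Fluoride cleavage of the aryl silyl ether under weakly acidic conditions avoids phenoxide formation and hence translactonisation to O5 or opening of the aryl lactone, and leaves the C4 stereocentre untouched.

Compound list
1 | 3-phenylglutaric anhydride | O=C1CC(c2ccccc2)CC(=O)O1 | starting material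
2 | (3S)-5-methoxy-5-oxo-3-phenylpentanoic acid | COC(=O)C[C@@H](c1ccccc1)CC(=O)O | intermediate
3 | methyl (3S)-5-(1H-imidazol-1-yl)-5-oxo-3-phenylpentanoate | COC(=O)C[C@@H](c1ccccc1)CC(=O)n1ccnc1 | intermediate
4 | dimethyl (5S)-3-oxo-5-phenylheptanedioate | COC(=O)C[C@@H](c1ccccc1)CC(=O)CC(=O)OC | intermediate
5 | dimethyl (5S)-3-(tert-butyldimethylsilyloxy)-5-phenylhept-2-enedioate (E/Z not controlled) | COC(=O)C[C@@H](c1ccccc1)CC(O[Si](C)(C)C(C)(C)C)=CC(=O)OC | intermediate
6 | methyl (3R)-5-(tert-butyldimethylsilyloxy)-7-methoxy-3-phenyl-7-(trimethylsilyloxy)hepta-4,6-dienoate (double-bond geometry not controlled) | COC(=O)C[C@@H](c1ccccc1)C=C(O[Si](C)(C)C(C)(C)C)C=C(OC)O[Si](C)(C)C | intermediate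
7 | 3-phenylpropanoyl chloride | O=C(Cl)CCc1ccccc1 | starting material
8 | N-methoxy-N-methyl-3-phenylpropanamide | CON(C)C(=O)CCc1ccccc1 | intermediate
9 | ethoxyacetylene | CCOC#C | starting material
10 | lithium ethoxyacetylide | CCOC#C[Li] | intermediate
11 | lithium 1-ethoxy-3-[methoxy(methyl)amino]-5-phenylpent-1-yn-3-olate | CCOC#CC(O[Li])(CCc1ccccc1)N(C)OC | intermediate
12 | 1-ethoxy-5-phenylpent-1-yn-3-one | CCOC#CC(=O)CCc1ccccc1 | intermediate
13 | methyl (3R)-3-[2-(tert-butyldimethylsilyloxy)-6-ethoxy-4-methoxy-5-(3-phenylpropanoyl)-4-(trimethylsilyloxy)cyclohexa-2,5-dien-1-yl]-3-phenylpropanoate (ring stereocentres undefined) | COC(=O)C[C@@H](c1ccccc1)C1C(O[Si](C)(C)C(C)(C)C)=CC(OC)(O[Si](C)(C)C)C(C(=O)CCc2ccccc2)=C1OCC | intermediate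
14 | methyl (3S)-3-[6-(tert-butyldimethylsilyloxy)-2-ethoxy-3-(3-phenylpropanoyl)-4-(trimethylsilyloxy)phenyl]-3-phenylpropanoate | COC(=O)C[C@@H](c1ccccc1)c1c(O[Si](C)(C)C(C)(C)C)cc(O[Si](C)(C)C)c(C(=O)CCc2ccccc2)c1OCC | intermediate
15 | methyl (3S)-3-[6-(tert-butyldimethylsilyloxy)-2-ethoxy-4-hydroxy-3-(3-phenylpropanoyl)phenyl]-3-phenylpropanoate | COC(=O)C[C@@H](c1ccccc1)c1c(O[Si](C)(C)C(C)(C)C)cc(O)c(C(=O)CCc2ccccc2)c1OCC | intermediate
16 | methyl (3S)-3-[6-(tert-butyldimethylsilyloxy)-2,4-bis(dichloroboryloxy)-3-(3-phenylpropanoyl)phenyl]-3-phenylpropanoate | COC(=O)C[C@@H](c1ccccc1)c1c(O[Si](C)(C)C(C)(C)C)cc(OB(Cl)Cl)c(C(=O)CCc2ccccc2)c1OB(Cl)Cl | intermediate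
17 | methyl (3S)-3-[6-(tert-butyldimethylsilyloxy)-2,4-dihydroxy-3-(3-phenylpropanoyl)phenyl]-3-phenylpropanoate | COC(=O)C[C@@H](c1ccccc1)c1c(O[Si](C)(C)C(C)(C)C)cc(O)c(C(=O)CCc2ccccc2)c1O | intermediate
18 | (4S)-5-(tert-butyldimethylsilyloxy)-7-hydroxy-4-phenyl-8-(3-phenylpropanoyl)chroman-2-one | O=C1C[C@@H](c2ccccc2)c2c(O[Si](C)(C)C(C)(C)C)cc(O)c(C(=O)CCc3ccccc3)c2O1 | intermediate
19 | (4S)-5,7-dihydroxy-4-phenyl-8-(3-phenylpropanoyl)chroman-2-one | O=C1C[C@@H](c2ccccc2)c2c(O)cc(O)c(C(=O)CCc3ccccc3)c2O1 | target

Total step count: 10. Longest linear sequence: 8 steps (1 → 2 → 4 → 5 → 6 → 15 → 17 → 18 → 19); the ynone branch (7 → 8 → 12) adds 2 steps.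

Steps most likely to fail

Step 7. The bimolecular cycloaddition may be too slow, since the alkyne is deactivated by its own donor and the reacting diene terminus is substituted. Diene decomposition, attack through C6 of the diene, or retro-ene fragmentation of the ynol ether could then outrun ring formation. The fallback sets out from acid chloride 7 and comes back at 18, building the stereocentre on a preformed ring A. Friedel–Crafts acylation of phloroglucinol with 7 (AlCl3, PhNO2/CH2Cl2) should give 3-phenyl-1-(2,4,6-trihydroxyphenyl)propan-1-one F1. Selective silylation of the only non-chelated hydroxyl (TBSCl 1 equiv, imidazole, CH2Cl2, 0 °C) should give 1-[4-(tert-butyldimethylsilyloxy)-2,6-dihydroxyphenyl]-3-phenylpropan-1-one F2. Iminium-catalysed enantioselective Friedel–Crafts alkylation with (E)-cinnamaldehyde (diarylprolinol silyl ether, enantiomer chosen for 4S) would occur at the ring carbon between the free and the silylated oxygen. Hemiacetal closure by the only free neighbouring phenol should then give (4S)-1-[5-(tert-butyldimethylsilyloxy)-2,7-dihydroxy-4-phenylchroman-8-yl]-3-phenylpropan-1-one F3. Oxidation of the lactol (PhI(OAc)2, TEMPO, CH2Cl2) leads to 18. The weaknesses are the reduced nucleophilicity of the acylated ring and the uncertain enantioselectivity of the alkylation.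

Step 8. Dealkylation may stall because the ketone is already engaged in the boron chelate of the C7 phenol, and forcing conditions may strip the C5 silyl ether and so lose the regiocontrol of the lactonisation. The fallback sets out from Weinreb amide 8 (used with diene 6) and comes back at 17. It replaces ethyl by isopropyl, an aryl ether that BCl3 cleaves at 0 °C without needing chelation. Isopropanol, KH and trichloroethylene should give (E)-1,2-dichloro-1-(propan-2-yloxy)ethene F4. n-BuLi (2 equiv, THF, −78 → −40 °C) converts this into lithium (propan-2-yloxy)acetylide F5, which is acylated with 8 to give 5-phenyl-1-(propan-2-yloxy)pent-1-yn-3-one F6. Cycloaddition–aromatisation with 6 as in step 7, at or below 50 °C, should give methyl (3S)-3-[6-(tert-butyldimethylsilyloxy)-4-hydroxy-3-(3-phenylpropanoyl)-2-(propan-2-yloxy)phenyl]-3-phenylpropanoate F7. BCl3 (CH2Cl2, −78 → 0 °C) then gives 17.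

Step 4. Silylation of the spectator ester, incomplete γ-enolisation, or hydrolytic loss of the labile ketene acetal during isolation may spoil the diene. The fallback sets out from 5 and comes back at 15. It uses exhaustive hard enolisation in place of selective soft enolisation: LiN(i-Pr)2 (2.2 equiv) with Me3SiCl present as in situ quench (THF, −78 °C) enolises both the γ-position and the spectator ester. This should give (3S)-5-(tert-butyldimethylsilyloxy)-1,7-dimethoxy-3-phenyl-1,7-bis(trimethylsilyloxy)hepta-1,4,6-triene F8. Its spectator ester is masked as a simple silyl ketene acetal, far less nucleophilic than the doubly donor-substituted diene. The triene is taken through the conditions of step 7, and the acidic work-up returns the methyl ester together with the C7 phenol, which is 15.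

Further compounds
F1 | step 7 | 3-phenyl-1-(2,4,6-trihydroxyphenyl)propan-1-one | O=C(CCc1ccccc1)c1c(O)cc(O)cc1O
F2 | step 7 | 1-[4-(tert-butyldimethylsilyloxy)-2,6-dihydroxyphenyl]-3-phenylpropan-1-one | O=C(CCc1ccccc1)c1c(O)cc(O[Si](C)(C)C(C)(C)C)cc1O
F3 | step 7 | (4S)-1-[5-(tert-butyldimethylsilyloxy)-2,7-dihydroxy-4-phenylchroman-8-yl]-3-phenylpropan-1-one (C2 epimers) | OC1C[C@@H](c2ccccc2)c2c(O[Si](C)(C)C(C)(C)C)cc(O)c(C(=O)CCc3ccccc3)c2O1
F4 | step 8 | (E)-1,2-dichloro-1-(propan-2-yloxy)ethene | Cl/C=C(OC(C)C)/Cl
F5 | step 8 | lithium (propan-2-yloxy)acetylide | CC(C)OC#C[Li]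
F6 | step 8 | 5-phenyl-1-(propan-2-yloxy)pent-1-yn-3-one | CC(C)OC#CC(=O)CCc1ccccc1
F7 | step 8 | methyl (3S)-3-[6-(tert-butyldimethylsilyloxy)-4-hydroxy-3-(3-phenylpropanoyl)-2-(propan-2-yloxy)phenyl]-3-phenylpropanoate | COC(=O)C[C@@H](c1ccccc1)c1c(O[Si](C)(C)C(C)(C)C)cc(O)c(C(=O)CCc2ccccc2)c1OC(C)C
F8 | step 4 | (3S)-5-(tert-butyldimethylsilyloxy)-1,7-dimethoxy-3-phenyl-1,7-bis(trimethylsilyloxy)hepta-1,4,6-triene | COC(O[Si](C)(C)C)=C[C@@H](c1ccccc1)C=C(O[Si](C)(C)C(C)(C)C)C=C(OC)O[Si](C)(C)C
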